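**Retrosynthetic overview** (germacrane numbering: ring C1–C10, lactone carbons C11–C13 on C7 with O on C6, C14 on C10, C15 on C4)
1. Target 22 is reached from bicyclic aldehyde 20 by two functional-group steps only (C15 aldehyde reduction, C14 desilylation).
2. Key disconnection: the carbocycle bond C4–C5 together with the lactone bond O–C6. Acyclic aldehyde acid 18 is folded in one oxidative organocatalytic operation; the ten-membered ring closes first (C4 to C5), the γ-lactone second (C12 carboxylate to C6).
3. Enabling feature: C4 is the α-carbon of the C15 aldehyde (enamine radical cation), and C5=C6 is the terminal vinyl group of a pent-4-enoic acid unit C5=C6–C7–C11(=C13)–C12O2H, the future lactone ring. The radical formed at C6 therefore sits four atoms from the carboxylate, and the ring-cis C1=C10 olefin pre-folds the chain.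
4. 18 comes from 15 by acylation and unmasking; 15 comes from aldehyde 9 and dienyl bromide 13 by a catalytic asymmetric chromium allylation that forms C7–C8 and sets C7 and C8.
5. 9 comes from alkyne 1 (hydroxymethylation, anti-carbomagnesiation fixing the C1=C10 geometry, hydroboration, oxidation); 13 comes from acrolein and tert-butyl acrylate.

Key step: step 12

Assumption: the (S,S) ligand of step 8 and the (2R,5R) imidazolidinone of step 12 are the enantiomers expected from the usual shielding models to give 8R and 4S; if either sense proves opposite, its mirror-image form is used.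

**Step 1**
Reactants: 1 tert-butyl(hex-5-yn-1-yloxy)dimethylsilane
Product: 3 7-[(tert-butyldimethylsilyl)oxy]hept-2-yn-1-ol, via lithium acetylide 2 (not isolated)
Conditions: n-BuLi, THF, −78 °C; (CH2O)n, −78 °C → rt; then H2O
Reagents that add atoms: formaldehyde (from paraformaldehyde) C=O
Why: Deprotonation of the terminal alkyne and addition of the acetylide to formaldehyde is the standard hydroxymethylation giving the propargylic alcohol (C14–OH on C10≡C1); no stereocentre is formed.

**Step 2**
Reactants: 3 7-[(tert-butyldimethylsilyl)oxy]hept-2-yn-1-ol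
Product: 5 (2E)-7-[(tert-butyldimethylsilyl)oxy]-2-ethenylhept-2-en-1-ol, via magnesium chelate 4 (not isolated)
Conditions: CH2=CHMgBr (3.5 equiv), CuI (15 mol %), THF, 0 °C → reflux; then H2O
Reagents that add atoms: vinylmagnesium bromide C=C[Mg]Br
Why: Copper-catalysed anti-carbomagnesiation of a propargylic alcohol: the magnesium alkoxide directs vinyl transfer to C10 and magnesium to C1 within the five-membered chelate 4, so protonolysis should leave H1 cis to C14 and the new vinyl group (C9=C8) cis to C2, which is the ring-cis C1=C10 geometry of the target.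

**Step 3**
Reactants: 5 (2E)-7-[(tert-butyldimethylsilyl)oxy]-2-ethenylhept-2-en-1-ol
Product: 6 tert-butyl{[(2E)-7-[(tert-butyldimethylsilyl)oxy]-2-ethenylhept-2-en-1-yl]oxy}diphenylsilane
Conditions: TBDPSCl, imidazole, CH2Cl2, 0 °C → rt
Reagents that add atoms: tert-butyl(chloro)diphenylsilane CC(C)(C)[Si](Cl)(c1ccccc1)c1ccccc1
Why: Standard imidazole-mediated silylation of the primary allylic alcohol protects O14 with a group that should survive the later acid step.

**Step 4**
Reactants: 6 tert-butyl{[(2E)-7-[(tert-butyldimethylsilyl)oxy]-2-ethenylhept-2-en-1-yl]oxy}diphenylsilane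
Product: 8 (3E)-8-[(tert-butyldimethylsilyl)oxy]-3-{[(tert-butyldiphenylsilyl)oxy]methyl}oct-3-en-1-ol, via B-alkyl-9-BBN 7 (not isolated)
Conditions: 9-BBN, THF, 0 °C → rt; then NaOH, H2O2, 0 °C
Reagents that add atoms: hydrogen peroxide OO
Why: Hydroboration–oxidation with 9-BBN is selective for the terminal monosubstituted end of the 1,3-diene and places boron on C8 (anti-Markovnikov), leaving the trisubstituted C1=C10 olefin untouched.

**Step 5**
Reactants: 8 (3E)-8-[(tert-butyldimethylsilyl)oxy]-3-{[(tert-butyldiphenylsilyl)oxy]methyl}oct-3-en-1-ol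
Product: 9 (3E)-8-[(tert-butyldimethylsilyl)oxy]-3-{[(tert-butyldiphenylsilyl)oxy]methyl}oct-3-enal
Conditions: Dess–Martin periodinane, pyridine, CH2Cl2, 0 °C; used at once
Reagents that add atoms: none
Why: Dess–Martin oxidation under buffered non-basic conditions should give the β,γ-unsaturated aldehyde (C8) without migration of the C1=C10 double bond into conjugation.

**Step 6**
Reactants: 10 acrolein; 11 tert-butyl acrylate
Product: 12 tert-butyl 3-hydroxy-2-methylidenepent-4-enoate (racemic)
Conditions: DABCO (cat.), neat, rt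
Reagents that add atoms: none
Why: Morita–Baylis–Hillman reaction of the acrylate with the reactive aldehyde acrolein assembles C5–C6–C7–C11(=C13)–C12; the racemic carbinol centre is removed in step 7.

**Step 7**
Reactants: 12 tert-butyl 3-hydroxy-2-methylidenepent-4-enoate
Product: 13 tert-butyl (2Z)-2-(bromomethyl)penta-2,4-dienoate
Conditions: PBr3, Et2O, −10 → 0 °C
Reagents that add atoms: phosphorus tribromide BrP(Br)Br
Why: Allylic bromination with transposition (SN2′) should give the thermodynamically preferred conjugated (2Z)-dienoate, and any regioisomeric allylic bromide would converge to the same pentadienylchromium species in step 8.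

**Step 8**
Reactants: 9 (3E)-8-[(tert-butyldimethylsilyl)oxy]-3-{[(tert-butyldiphenylsilyl)oxy]methyl}oct-3-enal; 13 tert-butyl (2Z)-2-(bromomethyl)penta-2,4-dienoate
Product: 15 tert-butyl (3R,4R,6E)-11-[(tert-butyldimethylsilyl)oxy]-6-{[(tert-butyldiphenylsilyl)oxy]methyl}-3-ethenyl-4-hydroxy-2-methylideneundec-6-enoate, via trimethylsilyl ether 14 (not isolated)
Conditions: CrCl2 (10 mol %), 1,8-bis[(4S)-4-isopropyl-4,5-dihydro-1,3-oxazol-2-yl]-3,6-diphenyl-9H-carbazole (12 mol %), Mn powder, Me3SiCl, i-Pr2NEt (30 mol %), THF, rt; then citric acid, MeOH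
Reagents that add atoms: none
Why: Catalytic asymmetric Nozaki–Hiyama–Kishi allylation with a 2-(alkoxycarbonyl)allyl bromide: the pentadienylchromium reagent should react at its central carbon C7 through a chair transition state (SE2′) to give the skipped diene, the allyl geometry with the vinyl group cis to CH2Cr gives the syn C7/C8 relationship, the ligand directs attack to the Si face of the aldehyde (8R), and the bulky tert-butyl ester prevents lactonisation onto O8.

**Step 9**
Reactants: 15 tert-butyl (3R,4R,6E)-11-[(tert-butyldimethylsilyl)oxy]-6-{[(tert-butyldiphenylsilyl)oxy]methyl}-3-ethenyl-4-hydroxy-2-methylideneundec-6-enoate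
Product: 16 tert-butyl (3R,4R,6E)-11-[(tert-butyldimethylsilyl)oxy]-6-{[(tert-butyldiphenylsilyl)oxy]methyl}-3-ethenyl-2-methylidene-4-[(2-methylprop-2-enoyl)oxy]undec-6-enoate
Conditions: methacrylic anhydride, Et3N, DMAP (cat.), CH2Cl2, 0 °C → rt
Reagents that add atoms: methacrylic anhydride CC(=C)C(=O)OC(=O)C(C)=C
Why: DMAP-catalysed acylation of the secondary alcohol installs the C8 methacrylate of the target and blocks O8, so that only O–C6 lactonisation is possible later.

**Step 10**
Reactants: 16 tert-butyl (3R,4R,6E)-11-[(tert-butyldimethylsilyl)oxy]-6-{[(tert-butyldiphenylsilyl)oxy]methyl}-3-ethenyl-2-methylidene-4-[(2-methylprop-2-enoyl)oxy]undec-6-enoate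
Product: 17 (3R,4R,6E)-6-{[(tert-butyldiphenylsilyl)oxy]methyl}-3-ethenyl-11-hydroxy-2-methylidene-4-[(2-methylprop-2-enoyl)oxy]undec-6-enoic acid
Conditions: CF3CO2H/CH2Cl2/H2O (10:30:1), 0 °C → rt
Reagents that add atoms: none
Why: Acidolysis should remove the tert-butyl ester (loss of 2-methylpropene) and the primary TBS ether in one operation, while the TBDPS ether, the methacrylate and the skipped diene are expected to tolerate trifluoroacetic acid.

**Step 11**
Reactants: 17 (3R,4R,6E)-6-{[(tert-butyldiphenylsilyl)oxy]methyl}-3-ethenyl-11-hydroxy-2-methylidene-4-[(2-methylprop-2-enoyl)oxy]undec-6-enoic acid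
Product: 18 (3R,4R,6E)-6-{[(tert-butyldiphenylsilyl)oxy]methyl}-3-ethenyl-2-methylidene-4-[(2-methylprop-2-enoyl)oxy]-11-oxoundec-6-enoic acid
Conditions: Dess–Martin periodinane, CH2Cl2, 0 °C → rt
Reagents that add atoms: none
Why: Dess–Martin oxidation of the primary alcohol tolerates the free carboxylic acid and all four olefins and stops at the C15 aldehyde.

**Step 12**
Reactants: 18 (3R,4R,6E)-6-{[(tert-butyldiphenylsilyl)oxy]methyl}-3-ethenyl-2-methylidene-4-[(2-methylprop-2-enoyl)oxy]-11-oxoundec-6-enoic acid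
Product: 20 [(3aS,4R,6E,10S,11aR)-6-{[(tert-butyldiphenylsilyl)oxy]methyl}-10-formyl-3-methylidene-2-oxo-2,3,3a,4,5,8,9,10,11,11a-decahydrocyclodeca[b]furan-4-yl] 2-methylprop-2-enoate, via enamine 19 (not isolated)
Conditions: (2R,5R)-5-benzyl-2-tert-butyl-3-methylimidazolidin-4-one·CF3CO2H (30 mol %), Cu(OTf)2 (2.5 equiv), CF3CO2Na (2 equiv), H2O (2 equiv), i-PrCN/DME (1:1), rt, 18 added by syringe pump (final concentration ≤ 3 mM)
Reagents that add atoms: none
Why: Proposed new method: the C15 aldehyde condenses with the imidazolidinone to give enamine 19, one-electron oxidation by Cu(OTf)2 makes an electrophilic three-π-electron radical cation at C4 that adds 10-endo-trig to the terminal vinyl carbon C5, and the resulting secondary C6 radical is captured by the divalent copper held on the C12 carboxylate and released by C–O bond formation (formally 5-exo closure of the γ-lactone) before hydrolysis frees 20 and the catalyst. The closest known reactions are organo-SOMO additions of aldehyde-derived enamine radical cations to olefins (intramolecular α-alkylation with simple olefins in five- to seven-membered ring closures, Cu(OTf)2-driven polyene cyclisation, carbo-oxidation of styrenes) and copper-mediated radical carbolactonisation of pent-4-enoic acids; new are the ten-membered ring size and the union of the two events. C4 is set by the catalyst: the E-enamine radical cation lies away from the tert-butyl group and the benzyl group blocks one face, so C5 should bond to the open face to give 4S regardless of the distant C7 and C8 centres. C6 is set by C7: the carboxylate on C11 should deliver oxygen to the face of C6 that places C5 and C8 trans on the forming lactone (least eclipsing, as in thermodynamic halolactonisation of 3-substituted pent-4-enoic acids), giving 6R. Chemoselectivity rests on polarity and geometry: the electrophilic radical cation should ignore the electron-poor acrylic acid and methacrylate double bonds, the only other electron-rich olefin C1=C10 is reachable from C4 only by 4-exo or 5-endo closure, and slow addition together with the cis C1=C10 turn favours ring closure over oligomerisation.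

**Step 13**
Reactants: 20 [(3aS,4R,6E,10S,11aR)-6-{[(tert-butyldiphenylsilyl)oxy]methyl}-10-formyl-3-methylidene-2-oxo-2,3,3a,4,5,8,9,10,11,11a-decahydrocyclodeca[b]furan-4-yl] 2-methylprop-2-enoate
Product: 21 [(3aS,4R,6E,10S,11aR)-6-{[(tert-butyldiphenylsilyl)oxy]methyl}-10-(hydroxymethyl)-3-methylidene-2-oxo-2,3,3a,4,5,8,9,10,11,11a-decahydrocyclodeca[b]furan-4-yl] 2-methylprop-2-enoate
Conditions: NaBH4, CeCl3·7H2O, MeOH/THF, −78 °C
Reagents that add atoms: none
Why: Luche reduction should reduce the aldehyde at low temperature much faster than it touches the α-methylene lactone or the methacrylate, and C4 is not epimerised because the aldehyde is consumed at −78 °C.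

**Step 14**
Reactants: 21 [(3aS,4R,6E,10S,11aR)-6-{[(tert-butyldiphenylsilyl)oxy]methyl}-10-(hydroxymethyl)-3-methylidene-2-oxo-2,3,3a,4,5,8,9,10,11,11a-decahydrocyclodeca[b]furan-4-yl] 2-methylprop-2-enoate
Product: 22 [(3aS,4R,6E,10S,11aR)-6,10-bis(hydroxymethyl)-3-methylidene-2-oxo-2,3,3a,4,5,8,9,10,11,11a-decahydrocyclodeca[b]furan-4-yl] 2-methylprop-2-enoate (CNP0546547.2)
Conditions: HF·pyridine, pyridine, THF, 0 °C → rt
Reagents that add atoms: none
Why: Fluoride-mediated desilylation under buffered, weakly acidic conditions should cleave the primary allylic TBDPS ether without acyl migration or conjugate addition to the α-methylene lactone.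

**Compound list**
1 | tert-butyl(hex-5-yn-1-yloxy)dimethylsilane | C#CCCCCO[Si](C)(C)C(C)(C)C | starting material
2 | lithium acetylide of 1: {6-[(tert-butyldimethylsilyl)oxy]hex-1-yn-1-yl}lithium | [Li]C#CCCCCO[Si](C)(C)C(C)(C)C | intermediate
3 | 7-[(tert-butyldimethylsilyl)oxy]hept-2-yn-1-ol | OCC#CCCCCO[Si](C)(C)C(C)(C)C | intermediate
4 | magnesium chelate: 3-{4-[(tert-butyldimethylsilyl)oxy]butyl}-4-ethenyl-2,5-dihydro-1,2-oxamagnesole | C=CC1=C(CCCCO[Si](C)(C)C(C)(C)C)[Mg]OC1 | intermediate
5 | (2E)-7-[(tert-butyldimethylsilyl)oxy]-2-ethenylhept-2-en-1-ol | OC/C(C=C)=C/CCCCO[Si](C)(C)C(C)(C)C | intermediate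
6 | tert-butyl{[(2E)-7-[(tert-butyldimethylsilyl)oxy]-2-ethenylhept-2-en-1-yl]oxy}diphenylsilane | C=C/C(CO[Si](c1ccccc1)(c1ccccc1)C(C)(C)C)=C\CCCCO[Si](C)(C)C(C)(C)C | intermediate
7 | B-alkyl-9-BBN: 9-[(3E)-8-[(tert-butyldimethylsilyl)oxy]-3-{[(tert-butyldiphenylsilyl)oxy]methyl}oct-3-en-1-yl]-9-borabicyclo[3.3.1]nonane | B1(CC/C(CO[Si](c2ccccc2)(c2ccccc2)C(C)(C)C)=C\CCCCO[Si](C)(C)C(C)(C)C)C2CCCC1CCC2 | intermediate
8 | (3E)-8-[(tert-butyldimethylsilyl)oxy]-3-{[(tert-butyldiphenylsilyl)oxy]methyl}oct-3-en-1-ol | OCC/C(CO[Si](c1ccccc1)(c1ccccc1)C(C)(C)C)=C\CCCCO[Si](C)(C)C(C)(C)C | intermediate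
9 | (3E)-8-[(tert-butyldimethylsilyl)oxy]-3-{[(tert-butyldiphenylsilyl)oxy]methyl}oct-3-enal | O=CC/C(CO[Si](c1ccccc1)(c1ccccc1)C(C)(C)C)=C\CCCCO[Si](C)(C)C(C)(C)C | intermediate
10 | acrolein (prop-2-enal) | C=CC=O | starting material
11 | tert-butyl acrylate | C=CC(=O)OC(C)(C)C | starting material
12 | tert-butyl 3-hydroxy-2-methylidenepent-4-enoate (racemic) | C=CC(O)C(=C)C(=O)OC(C)(C)C | intermediate
13 | tert-butyl (2Z)-2-(bromomethyl)penta-2,4-dienoate | BrC/C(C(=O)OC(C)(C)C)=C\C=C | intermediate
14 | trimethylsilyl ether of 15 (O8–SiMe3) | C=C(C(=O)OC(C)(C)C)[C@@H](C=C)[C@H](O[Si](C)(C)C)C/C(CO[Si](c1ccccc1)(c1ccccc1)C(C)(C)C)=C\CCCCO[Si](C)(C)C(C)(C)C | intermediate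
15 | tert-butyl (3R,4R,6E)-11-[(tert-butyldimethylsilyl)oxy]-6-{[(tert-butyldiphenylsilyl)oxy]methyl}-3-ethenyl-4-hydroxy-2-methylideneundec-6-enoate (syn C7/C8; germacrane C8 R) | C=C(C(=O)OC(C)(C)C)[C@@H](C=C)[C@H](O)C/C(CO[Si](c1ccccc1)(c1ccccc1)C(C)(C)C)=C\CCCCO[Si](C)(C)C(C)(C)C | intermediate
16 | tert-butyl (3R,4R,6E)-11-[(tert-butyldimethylsilyl)oxy]-6-{[(tert-butyldiphenylsilyl)oxy]methyl}-3-ethenyl-2-methylidene-4-[(2-methylprop-2-enoyl)oxy]undec-6-enoate | C=C(C(=O)OC(C)(C)C)[C@@H](C=C)[C@H](OC(=O)C(C)=C)C/C(CO[Si](c1ccccc1)(c1ccccc1)C(C)(C)C)=C\CCCCO[Si](C)(C)C(C)(C)C | intermediate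
17 | (3R,4R,6E)-6-{[(tert-butyldiphenylsilyl)oxy]methyl}-3-ethenyl-11-hydroxy-2-methylidene-4-[(2-methylprop-2-enoyl)oxy]undec-6-enoic acid | C=C(C(=O)O)[C@@H](C=C)[C@H](OC(=O)C(C)=C)C/C(CO[Si](c1ccccc1)(c1ccccc1)C(C)(C)C)=C\CCCCO | intermediate
18 | (3R,4R,6E)-6-{[(tert-butyldiphenylsilyl)oxy]methyl}-3-ethenyl-2-methylidene-4-[(2-methylprop-2-enoyl)oxy]-11-oxoundec-6-enoic acid | C=C(C(=O)O)[C@@H](C=C)[C@H](OC(=O)C(C)=C)C/C(CO[Si](c1ccccc1)(c1ccccc1)C(C)(C)C)=C\CCCC=O | intermediate
19 | (E)-enamine of 18 with (2R,5R)-5-benzyl-2-tert-butyl-3-methylimidazolidin-4-one (N–C15H=C4H) | CN1C(=O)[C@@H](Cc2ccccc2)N(/C=C/CC/C=C(/CO[Si](c2ccccc2)(c2ccccc2)C(C)(C)C)C[C@@H](OC(=O)C(C)=C)[C@H](C=C)C(=C)C(=O)O)[C@H]1C(C)(C)C | intermediate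
20 | [(3aS,4R,6E,10S,11aR)-6-{[(tert-butyldiphenylsilyl)oxy]methyl}-10-formyl-3-methylidene-2-oxo-2,3,3a,4,5,8,9,10,11,11a-decahydrocyclodeca[b]furan-4-yl] 2-methylprop-2-enoate (germacrane 4S,6R,7S,8R; C15 aldehyde) | C=C(C)C(=O)O[C@@H]1C/C(CO[Si](c3ccccc3)(c3ccccc3)C(C)(C)C)=C\CC[C@H](C=O)C[C@H]2OC(=O)C(=C)[C@H]12 | intermediate
21 | [(3aS,4R,6E,10S,11aR)-6-{[(tert-butyldiphenylsilyl)oxy]methyl}-10-(hydroxymethyl)-3-methylidene-2-oxo-2,3,3a,4,5,8,9,10,11,11a-decahydrocyclodeca[b]furan-4-yl] 2-methylprop-2-enoate | C=C(C)C(=O)O[C@@H]1C/C(CO[Si](c3ccccc3)(c3ccccc3)C(C)(C)C)=C\CC[C@H](CO)C[C@H]2OC(=O)C(=C)[C@H]12 | intermediate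
22 | [(3aS,4R,6E,10S,11aR)-6,10-bis(hydroxymethyl)-3-methylidene-2-oxo-2,3,3a,4,5,8,9,10,11,11a-decahydrocyclodeca[b]furan-4-yl] 2-methylprop-2-enoate (CNP0546547.2) | C=C(C)C(=O)O[C@@H]1C/C(CO)=C\CC[C@H](CO)C[C@H]2OC(=O)C(=C)[C@H]12 | target

**Step count and risks**
Total steps: 14. Longest linear sequence: 12 steps (steps 1–5 and 8–14 from 1); the bromide branch (steps 6–7) joins at step 8.

Steps most likely to fail:

1. Step 12 (Proposed new method). The ten-membered ring closure may be too slow, so that bimolecular coupling or α-oxygenation of the enamine radical cation takes over. The C6 radical may undergo oxidative elimination instead of C–O bond formation. The lactone may close on the wrong face of C6. Fallback, which separates the two bond formations and closes the ring by a polar reaction: it sets out from 17. Thermodynamic iodolactonisation (I2, MeCN, 0 °C, no base) should give the trans-fused iodolactone alcohol F1, which fixes O–C6 and the C6 configuration first. Dess–Martin oxidation gives the iodolactone aldehyde F2. An amine-catalysed intramolecular α-alkylation of the aldehyde by the primary iodide (α-methylproline of the appropriate configuration, Et3N, CHCl3, high dilution) then closes C4–C5 by SN2 displacement and comes back to the route at 20. Both reaction types are established, though the alkylation is precedented for small rings and its rate at this ring size is the weak point of the fallback.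

2. Step 8. The pentadienylchromium reagent may attack through its terminal carbon, the chiral complex may discriminate the aldehyde faces poorly, or the β,γ-double bond of 9 may migrate into conjugation. Fallback, which replaces asymmetric catalysis by a racemic coupling and resolution: it sets out from 9 and 13. Indium-mediated Barbier coupling (In powder, THF/H2O, rt), which is γ- and syn-selective for 2-(bromomethyl)acrylates, gives the racemic syn adduct. The enantiomers are separated by preparative chromatography on a chiral stationary phase; ent-15 F3 is discarded, and the route is rejoined at 15.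

3. Step 10. Trifluoroacetic acid may partly remove the TBDPS group or protonate the C1=C10 olefin. Fallback, a stepwise non-protic unmasking: it sets out from 16. PPTS in MeOH removes only the primary TBS ether to give alcohol ester F4. Me3SiOTf with 2,6-lutidine (CH2Cl2, 0 °C) converts the tert-butyl ester into the trimethylsilyl ester and silylates O15, giving bis-silyl compound F5, which is hydrolysed on aqueous work-up (pH 5 buffer) to rejoin the route at 17.

**Further compounds**
F1 | step 12 | trans-fused iodolactone alcohol: 6,12-lactone of 17 with C5–I and free C15–OH | IC[C@H]1OC(=O)C(=C)[C@@H]1[C@H](OC(=O)C(C)=C)C/C(CO[Si](c2ccccc2)(c2ccccc2)C(C)(C)C)=C\CCCCO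
F2 | step 12 | iodolactone aldehyde (C5–I; C15 aldehyde) | IC[C@H]1OC(=O)C(=C)[C@@H]1[C@H](OC(=O)C(C)=C)C/C(CO[Si](c2ccccc2)(c2ccccc2)C(C)(C)C)=C\CCCC=O
F3 | step 8 | ent-15: tert-butyl (3S,4S,6E)-11-[(tert-butyldimethylsilyl)oxy]-6-{[(tert-butyldiphenylsilyl)oxy]methyl}-3-ethenyl-4-hydroxy-2-methylideneundec-6-enoate | C=C(C(=O)OC(C)(C)C)[C@H](C=C)[C@@H](O)C/C(CO[Si](c1ccccc1)(c1ccccc1)C(C)(C)C)=C\CCCCO[Si](C)(C)C(C)(C)C
F4 | step 10 | tert-butyl (3R,4R,6E)-6-{[(tert-butyldiphenylsilyl)oxy]methyl}-3-ethenyl-11-hydroxy-2-methylidene-4-[(2-methylprop-2-enoyl)oxy]undec-6-enoate | C=C(C(=O)OC(C)(C)C)[C@@H](C=C)[C@H](OC(=O)C(C)=C)C/C(CO[Si](c1ccccc1)(c1ccccc1)C(C)(C)C)=C\CCCCO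
F5 | step 10 | trimethylsilyl (3R,4R,6E)-6-{[(tert-butyldiphenylsilyl)oxy]methyl}-3-ethenyl-2-methylidene-4-[(2-methylprop-2-enoyl)oxy]-11-[(trimethylsilyl)oxy]undec-6-enoate | C=C(C(=O)O[Si](C)(C)C)[C@@H](C=C)[C@H](OC(=O)C(C)=C)C/C(CO[Si](c1ccccc1)(c1ccccc1)C(C)(C)C)=C\CCCCO[Si](C)(C)C
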